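## Analysis of the target

The target is a 2,5-diaryl-3,4-dimethyltetrahydrofuran, numbered O1, C2, C3, C4, C5. Its two guaiacyl rings, ring A on C2 and ring B on C5, each carry on the para oxygen a 1-(3,4-dimethoxyphenyl)-1-hydroxypropan-2-yl arm. The ring is (2S,3R,4R,5R): ring A is cis to the C3 methyl, the two methyls are trans, and ring B is trans to the C4 methyl, so the aryl groups are 2,5-cis and the core has one cis end and one trans end. Both arms are threo (syn), but the ring A arm is (1R,2R) and the ring B arm is (1S,2S). The molecule therefore has no symmetry element, and the two rings must be told apart from the first C–C bond onward; there are eight stereocenters in all. The sensitive sites are C2 and C5, both benzylic ether carbons next to p-alkoxyaryl rings, which ionise under acid and then epimerise towards the all-trans ring. Also sensitive are the benzylic carbinols of the arms and, at the ketone stage, the aryloxy-bearing carbon next to the carbonyl. The hard part is the cis relation at C2, which is the less stable one, beside two trans relations, in the correct absolute sense relative to two enantiomeric arms. The strategy rests on this feature: C2 and C5 are both benzylic and both bonded to O1, and C2–C3 and C5–C4 are each the Cα–Cβ bond of an isoeugenol unit. Deleting O1 and joining C2 to C5 gives the all-trans head-to-head cyclobutane dimer of two (E)-isoeugenol ethers, which differs from the core by one oxygen atom and by the configuration at C2.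

## Retrosynthetic reasoning

**Ring A arm.** Target 23 is taken back at the carbinol C–H bond to ketone 22. The bond between the ring A phenol oxygen and the arm carbon next to the carbonyl is then cut, giving phenol 17 and the (S)-keto tosylate 21. Cutting this C–O bond, and not the aryl–O bond, leaves the phenol oxygen on the core, where isoeugenol already provides it, and places the electrophilic carbon next to a carbonyl, where SN2 displacement with inversion is reliable. The forward sequence must invert that carbon cleanly and then reduce the ketone to the threo alcohol under Felkin–Anh control.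

**Ring B arm and the order of the arms.** The arms are enantiomeric, so they are attached one at a time. Phenol 17 comes from benzyl ether 16, which is taken back in the same way to ketone 15, and then to phenol 9 and the (R)-keto tosylate 14. Phenol 9 comes from pivalate 8. The benzyl ether on ring A and the pivalate on ring B are orthogonal masks, and they also make ring A the better electron donor and ring B the poorer one, which the key step needs.

**Key disconnection.** In 8 the bonds O1–C2 and O1–C5 are cut and C2 is joined to C5, giving cyclobutane 7. This removes the heteroatom and returns the core to a pure dimer of two C6–C3 units with both methyls and both aryls in place and the trans relations C3/C4 and C4/C5 already set. The forward reaction must break the C2–C5 bond of 7, place oxygen on C2 with inversion, and close the ring onto C5 trans to the C4 methyl.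

**Cyclobutane.** Cyclobutane 7 is one enantiomer of racemate 6. In 6 the bonds C3–C4 and C2–C5 are cut, giving the two alkenes 3 and 5. The forward reaction is a hole-catalysed crossed [2+2] cycloaddition, which gives the head-to-head all-trans ring but no absolute control, so 6 is resolved.

**Alkenes.** Alkenes 3 and 5 come from phenol 1 by O-benzylation with 2 and O-acylation with 4.

**Arm electrophiles.** Tosylates 14 and 21 are taken back at the O–S bond to hydroxy ketones 13 and 20. These are cut at the aryl–carbonyl bond into aryl Grignard reagent 12 and lactamides 11 and 19, which come from lactate esters 10 and 18. The chiral pool fixes the arm carbon that is later inverted.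

## Alternatives that were turned down

**Alternative 1:** The disconnection cuts C2–C3 and C4–C5, with C2 as a carbonyl carbon. In the forward direction amide A1 is turned into its keteniminium salt with Tf2O and a hindered pyridine and adds to alkene A2, giving after hydrolysis cyclobutanone A3. Baeyer–Villiger oxidation with migration of the benzylic carbon gives lactone A4, and ring A would be added as an aryl nucleophile, followed by ionic reduction of the hemiketal.

- For it: the C2-symmetric amine of A1 sets the absolute configuration, so no resolution is needed. The geometry of A2 is carried into the trans methyls, and the aryl-bearing carbon α to the ketone equilibrates to trans. On absolute stereocontrol this alternative is stronger than the chosen strategy.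
- Against it: the electron-rich arene of A1 is exposed to Tf2O and to its own keteniminium ion, and an unactivated, gaseous 1,2-disubstituted alkene is the least reactive partner class. The decisive point is that C2 is made last, by hydride addition to the 2-aryl oxocarbenium ion derived from A4. With both methyls pseudo-equatorial in the envelope, inside attack puts hydride cis to the C3 methyl and ring A trans to it, which is the all-trans core and not the target.
- Comparison: the chosen strategy sets C2 by inversion in the bond-forming event itself and not by a facial preference that opposes the target. It reaches the core in five steps against six or seven, at the price of a resolution and an unproven key step.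

**Alternative 2:** The disconnection cuts C4–C5 and leaves C3 as a carbonyl. In the forward direction Me2AlCl ionises the bond between the acetal carbon and the enol ether oxygen of dioxolane A5, and the aluminium enolate carbon recloses on the oxocarbenium carbon (a Petasis–Ferrier-type rearrangement), giving furanone A6.

- For it: the rearrangement type is known. It gives the 2,5-cis diaryl relation, which the target has, and it differentiates the two rings by construction. The absolute configuration can come from an enantiopure α-hydroxy acid. On precedent for the key step it is stronger than the chosen strategy.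
- Against it: A6 lacks the C3 methyl. It has to be installed by methylenation and face-selective hydrogenation, and the hydrogenation conflicts with the ring A benzyl ether. C2 of A6 is benzylic, α to oxygen and α to the ketone, so the very centre that is the less stable one in the target is the easiest to epimerise. The C4 configuration depends on the ethylidene geometry of A5 (drawn as Z), which carbonyl ethylidenation of a dioxolanone does not deliver cleanly.
- Comparison: about eight or nine steps to the core against five. The chosen strategy has both methyls in place from the outset and has no enolisable centre next to C2.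

**Alternative 3:** The disconnection cuts O1–C2 and C4–C5. In the forward direction, under Sn(OTf)2, the oxygen of aldehyde A8 opens donor–acceptor cyclopropane A7 at its benzylic carbon with inversion, and the malonate carbon closes on the oxocarbenium carbon, giving tetrahydrofuran diester A9.

- For it: this cycloaddition type is well established, gives 2,5-cis products and is stereospecific with inversion at the donor carbon. It uses the same stereochemical logic at C2 as the chosen strategy, but in proven form.
- Against it: C4 arrives as a quaternary malonate carbon. Both esters must be removed and one turned into a methyl, with C4 set by a protonation (dealkoxycarbonylation, reduction, activation, deoxygenation: four or five steps). Enantiopure A7, with a strongly donating p-benzyloxyaryl group and a methyl on the ring, is hard to make. Such cyclopropanes also ionise to the ring-opened zwitterion under the Lewis acid, which erodes the stereochemical information.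
- Comparison: the chosen strategy introduces no carbon that is excised later, and all twenty core carbons come from two isoeugenol units. It is weaker only in that its inversion step is still to be demonstrated.

Key step: step 5

## Remarks and assumptions

- Ring A is the guaiacyl ring on C2 and ring B the one on C5; threo means syn in the zigzag drawing.
- Commercial trans-isoeugenol is taken as the (E)-isomer.
- The absolute configuration of 7 is assumed to be assigned, before it is carried forward, by X-ray anomalous dispersion on a crystalline derivative (for example camphanate F11).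

## Route

Step 1
Reactants: 1 (E)-isoeugenol; 2 benzyl bromide
Product: 3 (E)-isoeugenol benzyl ether, (E)-1-(benzyloxy)-2-methoxy-4-(prop-1-enyl)benzene
Conditions: K2CO3, acetone, reflux
Reagents that add atoms: none
Why: Williamson etherification of the phenoxide by SN2 on the benzylic bromide; the propenyl group is not touched and keeps its E geometry.

Step 2
Reactants: 1 (E)-isoeugenol; 4 pivaloyl chloride
Product: 5 (E)-isoeugenol pivalate, (E)-2-methoxy-4-(prop-1-enyl)phenyl 2,2-dimethylpropanoate
Conditions: Et3N, DMAP (cat.), CH2Cl2, 0 °C to rt
Reagents that add atoms: none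
Why: O-acylation of the phenol under nucleophilic catalysis; the phenol is the only nucleophile and the alkene is inert.

Step 3
Reactants: 3 (E)-isoeugenol benzyl ether; 5 (E)-isoeugenol pivalate
Product: 6 racemic all-trans 1-[4-(benzyloxy)-3-methoxyphenyl]-2-[3-methoxy-4-(pivaloyloxy)phenyl]-3,4-dimethylcyclobutane
Conditions: 5 (5 equiv), 2,4,6-tris(4-methoxyphenyl)pyrylium tetrafluoroborate (3 mol %), anthracene (0.5 equiv), acetone, 450 nm LEDs, 0 °C, slow addition of 3
Reagents that add atoms: none
Why: Hole-catalysed (radical-cation) crossed [2+2] cycloaddition, a known reaction type of anethole- and isoeugenol-type alkenes with a less oxidisable styrene in excess; the relay oxidises only 3, whose radical cation adds β-carbon to β-carbon to 5 (head-to-head), and the bis-benzylic 1,4-radical cation closes and is reduced back. The stepwise closure should place all four substituents trans, which sets the relative configuration of C3 and C4; the product is racemic.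

Step 4
Reactants: 6 racemic all-trans cyclobutane
Product: 7 (1S,2S,3R,4R)-1-[4-(benzyloxy)-3-methoxyphenyl]-2-[3-methoxy-4-(pivaloyloxy)phenyl]-3,4-dimethylcyclobutane (C1 carries ring A, C2 ring B)
Conditions: preparative SFC, amylose tris(3,5-dimethylphenylcarbamate) phase, CO2/iPrOH
Reagents that add atoms: none
Why: Resolution of enantiomers by chromatography on a chiral stationary phase; no bond is formed, and this fixes the absolute configuration of C3 and C4 of the target. The other enantiomer can in principle be returned to 3 and 5 by hole-catalysed cycloreversion.

Step 5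
Reactants: 7 (1S,2S,3R,4R)-cyclobutane
Product: 8 (2S,3R,4R,5R)-2-[4-(benzyloxy)-3-methoxyphenyl]-5-[3-methoxy-4-(pivaloyloxy)phenyl]-3,4-dimethyltetrahydrofuran (ring A cis to the C3 methyl, methyls trans, ring B trans to the C4 methyl)
Conditions: constant-current electrolysis, undivided cell, reticulated vitreous carbon anode, Pt cathode, LiClO4 (0.1 M), 2,6-lutidine (2 equiv), MeCN/H2O 9:1, 0 °C, about 2.2 F/mol
Reagents that add atoms: water, O
Why: Proposed new method: one-electron oxidation at the anode should take the electron from ring A, the better donor, and delocalise the hole into the strained cyclobutane bond between the two benzylic carbons (future C2–C5), which stretches to a one-electron bond with positive charge at the ring A carbon and spin at the ring B carbon. Water then attacks the ring A carbon from the side opposite the departing ring B carbon (three-electron SN2), which forms O1–C2 with inversion and turns the trans relation of ring A and the C3 methyl into the cis relation of the target, while 2,6-lutidine takes the proton. The ring-opened benzylic radical at C5 is oxidised at the anode to the cation, and the new hydroxyl closes on it in a 5-exo-trig mode (the quinoid C5–aryl bond stays outside the ring), forming O1–C5. C5 is set in this closure, because the planar cation is attacked on the face that leaves ring B trans to the C4 methyl in the envelope transition state, and C3 and C4 are carried over unchanged from 7. The closest known reaction types are the anodic dimerisation–hydration of anethole-type alkenes to 2,5-diaryl-3,4-dimethyltetrahydrofurans, which ends in the same hydroxyl capture of a benzylic cation, and the nucleophile-assisted opening of arylcyclopropane radical cations, which goes with inversion; neither has been shown on a cyclobutane C–C bond. The step needs site selectivity (water at C2, not C5) and a stereospecific capture that is faster than cycloreversion to 3 and 5; the first is secured by the donor gap between the benzyloxy ring and the pivaloyloxy ring, the second is favoured by the strain released, the high water concentration, the low temperature and the buffered medium, which also protects C2 of 8 from acid epimerisation. The cathode reduces the liberated protons to H2, so the electron-rich rings meet no chemical oxidant.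

Step 6
Reactants: 8 tetrahydrofuran with ring A benzyl ether and ring B pivalate
Product: 9 (2S,3R,4R,5R)-2-[4-(benzyloxy)-3-methoxyphenyl]-5-(4-hydroxy-3-methoxyphenyl)-3,4-dimethyltetrahydrofuran
Conditions: NaOMe, MeOH/THF, rt; aq NH4Cl
Reagents that add atoms: none
Why: Methanolysis (transesterification) of the aryl pivalate; the benzyl ether and the ring ethers are inert to methoxide, and no stereocenter is involved.

Step 7
Reactants: 10 methyl (R)-lactate
Product: 11 (R)-2-hydroxy-1-(pyrrolidin-1-yl)propan-1-one
Conditions: pyrrolidine (neat, 3 equiv), rt to 50 °C
Reagents that add atoms: pyrrolidine, C1CCNC1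
Why: Aminolysis of the activated α-hydroxy ester by a secondary amine; the stereocenter is not part of the reaction.

Step 8
Reactants: 11 (R)-lactic pyrrolidide; 12 (3,4-dimethoxyphenyl)magnesium bromide
Product: 13 (R)-1-(3,4-dimethoxyphenyl)-2-hydroxypropan-1-one
Conditions: 12 (2.5 equiv), THF, −20 to 0 °C; aq NH4Cl
Reagents that add atoms: none
Why: Grignard addition to a tertiary amide; the first equivalent forms the magnesium alkoxide, and the chelated tetrahedral adduct of the second resists further addition and enolisation until work-up, so the ketone is released with the α-centre intact.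

Step 9
Reactants: 13 (R)-hydroxy ketone
Product: 14 (R)-1-(3,4-dimethoxyphenyl)-1-oxopropan-2-yl 4-methylbenzenesulfonate
Conditions: TsCl, Et3N, DMAP (cat.), CH2Cl2, 0 °C
Reagents that add atoms: p-toluenesulfonyl chloride, Cc1ccc(cc1)S(Cl)(=O)=O
Why: O-sulfonylation of the secondary alcohol; the O–S bond is formed, so the configuration is retained.

Step 10
Reactants: 9 ring B phenol; 14 (R)-keto tosylate
Product: 15 ring B aryloxy ketone: core of 9 in which the ring B oxygen carries (S)-CH(CH3)–C(=O)–(3,4-dimethoxyphenyl)
Conditions: K2CO3, DMF, rt
Reagents that add atoms: none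
Why: SN2 displacement of a sulfonate next to a carbonyl by the phenoxide (Williamson-type etherification) with inversion, (R) to (S); the α-carbonyl activation lets it run at room temperature, where the cis-configured C2 is not at risk.

Step 11
Reactants: 15 ring B aryloxy ketone
Product: 16 ring B threo alcohol: core of 9 in which the ring B oxygen carries the (1S,2S)-1-(3,4-dimethoxyphenyl)-1-hydroxypropan-2-yl arm
Conditions: Bu4NBH4, CH2Cl2/MeOH, −40 to 0 °C
Reagents that add atoms: none
Why: Felkin–Anh-controlled hydride reduction; with the non-chelating ammonium counter-ion the aryloxy group stands anti to the incoming hydride, which passes the small hydrogen, and this should give the threo (1S,2S) alcohol, while the Cram-chelate path to the erythro isomer is shut off.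

Step 12
Reactants: 16 ring A benzyl ether with ring B arm
Product: 17 ring A phenol: (2S,3R,4R,5R)-2-(4-hydroxy-3-methoxyphenyl)-3,4-dimethyltetrahydrofuran carrying on C5 the ring B unit with its (1S,2S) arm
Conditions: H2 (1 atm), Pd/C (10 wt %), EtOAc, rt
Reagents that add atoms: none
Why: Hydrogenolysis of the aryl benzyl ether, which in a neutral solvent is much faster than cleavage of the ring benzylic ethers or of the benzylic carbinol; no stereocenter is involved.

Step 13
Reactants: 18 ethyl (S)-lactate
Product: 19 (S)-2-hydroxy-1-(pyrrolidin-1-yl)propan-1-one
Conditions: pyrrolidine (neat, 3 equiv), rt to 50 °C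
Reagents that add atoms: pyrrolidine, C1CCNC1
Why: Aminolysis of the lactate ester as in step 7, in the enantiomeric series.

Step 14
Reactants: 19 (S)-lactic pyrrolidide; 12 (3,4-dimethoxyphenyl)magnesium bromide
Product: 20 (S)-1-(3,4-dimethoxyphenyl)-2-hydroxypropan-1-one
Conditions: 12 (2.5 equiv), THF, −20 to 0 °C; aq NH4Cl
Reagents that add atoms: none
Why: Grignard addition to the tertiary amide through the chelated tetrahedral adduct as in step 8; the α-centre is retained.

Step 15
Reactants: 20 (S)-hydroxy ketone
Product: 21 (S)-1-(3,4-dimethoxyphenyl)-1-oxopropan-2-yl 4-methylbenzenesulfonate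
Conditions: TsCl, Et3N, DMAP (cat.), CH2Cl2, 0 °C
Reagents that add atoms: p-toluenesulfonyl chloride, Cc1ccc(cc1)S(Cl)(=O)=O
Why: O-sulfonylation with retention as in step 9.

Step 16
Reactants: 17 ring A phenol; 21 (S)-keto tosylate
Product: 22 ring A aryloxy ketone: 17 in which the ring A oxygen carries (R)-CH(CH3)–C(=O)–(3,4-dimethoxyphenyl)
Conditions: K2CO3, DMF, rt
Reagents that add atoms: none
Why: SN2 displacement next to the carbonyl with inversion, (S) to (R), as in step 10; the phenoxide is far more nucleophilic than the free secondary carbinol of the ring B arm, which carbonate does not deprotonate.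

Step 17
Reactants: 22 ring A aryloxy ketone
Product: 23 target, (1R,2R)-1-(3,4-dimethoxyphenyl)-2-{4-[(2S,3R,4R,5R)-5-(4-{[(1S,2S)-1-(3,4-dimethoxyphenyl)-1-hydroxypropan-2-yl]oxy}-3-methoxyphenyl)-3,4-dimethyltetrahydrofuran-2-yl]-2-methoxyphenoxy}propan-1-ol
Conditions: Bu4NBH4, CH2Cl2/MeOH, −40 to 0 °C
Reagents that add atoms: none
Why: Felkin–Anh-controlled reduction as in step 11, now on the (R)-aryloxy ketone, which should give the threo (1R,2R) arm; the existing carbinol only consumes hydride as its alkoxide.

## Compound list

1 | (E)-isoeugenol | C/C=C/c1ccc(O)c(OC)c1 | starting material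
2 | benzyl bromide | BrCc1ccccc1 | starting material
3 | (E)-isoeugenol benzyl ether | C/C=C/c1ccc(OCc2ccccc2)c(OC)c1 | intermediate
4 | pivaloyl chloride | CC(C)(C)C(Cl)=O | starting material
5 | (E)-isoeugenol pivalate | C/C=C/c1ccc(OC(=O)C(C)(C)C)c(OC)c1 | intermediate
6 | racemic all-trans 1-(ring A benzyl ether)-2-(ring B pivalate)-3,4-dimethylcyclobutane (one enantiomer drawn) | COc1cc(ccc1OCc1ccccc1)[C@@H]1[C@@H](c2ccc(OC(=O)C(C)(C)C)c(OC)c2)[C@H](C)[C@H]1C | intermediate
7 | (1S,2S,3R,4R)-1-[4-(benzyloxy)-3-methoxyphenyl]-2-[3-methoxy-4-(pivaloyloxy)phenyl]-3,4-dimethylcyclobutane, single enantiomer | COc1cc(ccc1OCc1ccccc1)[C@@H]1[C@@H](c2ccc(OC(=O)C(C)(C)C)c(OC)c2)[C@H](C)[C@H]1C | intermediate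
8 | (2S,3R,4R,5R)-2-[4-(benzyloxy)-3-methoxyphenyl]-5-[3-methoxy-4-(pivaloyloxy)phenyl]-3,4-dimethyltetrahydrofuran | COc1cc(ccc1OCc1ccccc1)[C@H]1O[C@@H](c2ccc(OC(=O)C(C)(C)C)c(OC)c2)[C@H](C)[C@H]1C | intermediate
9 | (2S,3R,4R,5R)-2-[4-(benzyloxy)-3-methoxyphenyl]-5-(4-hydroxy-3-methoxyphenyl)-3,4-dimethyltetrahydrofuran | COc1cc(ccc1OCc1ccccc1)[C@H]1O[C@@H](c2ccc(O)c(OC)c2)[C@H](C)[C@H]1C | intermediate
10 | methyl (R)-lactate | C[C@@H](O)C(=O)OC | starting material
11 | (R)-2-hydroxy-1-(pyrrolidin-1-yl)propan-1-one | C[C@@H](O)C(=O)N1CCCC1 | intermediate
12 | (3,4-dimethoxyphenyl)magnesium bromide (commercial THF solution) | COc1ccc([Mg]Br)cc1OC | starting material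
13 | (R)-1-(3,4-dimethoxyphenyl)-2-hydroxypropan-1-one | C[C@@H](O)C(=O)c1ccc(OC)c(OC)c1 | intermediate
14 | (R)-1-(3,4-dimethoxyphenyl)-1-oxopropan-2-yl 4-methylbenzenesulfonate | C[C@@H](OS(=O)(=O)c1ccc(C)cc1)C(=O)c1ccc(OC)c(OC)c1 | intermediate
15 | ring B (S)-aryloxy ketone on the benzyl-protected core | COc1cc(ccc1OCc1ccccc1)[C@H]1O[C@@H](c2ccc(O[C@@H](C)C(=O)c3ccc(OC)c(OC)c3)c(OC)c2)[C@H](C)[C@H]1C | intermediate
16 | ring B (1S,2S)-threo alcohol on the benzyl-protected core | COc1cc(ccc1OCc1ccccc1)[C@H]1O[C@@H](c2ccc(O[C@@H](C)[C@@H](O)c3ccc(OC)c(OC)c3)c(OC)c2)[C@H](C)[C@H]1C | intermediate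
17 | ring A phenol with ring B (1S,2S) arm | COc1cc(ccc1O)[C@H]1O[C@@H](c2ccc(O[C@@H](C)[C@@H](O)c3ccc(OC)c(OC)c3)c(OC)c2)[C@H](C)[C@H]1C | intermediate
18 | ethyl (S)-lactate | C[C@H](O)C(=O)OCC | starting material
19 | (S)-2-hydroxy-1-(pyrrolidin-1-yl)propan-1-one | C[C@H](O)C(=O)N1CCCC1 | intermediate
20 | (S)-1-(3,4-dimethoxyphenyl)-2-hydroxypropan-1-one | C[C@H](O)C(=O)c1ccc(OC)c(OC)c1 | intermediate
21 | (S)-1-(3,4-dimethoxyphenyl)-1-oxopropan-2-yl 4-methylbenzenesulfonate | C[C@H](OS(=O)(=O)c1ccc(C)cc1)C(=O)c1ccc(OC)c(OC)c1 | intermediate
22 | ring A (R)-aryloxy ketone with ring B (1S,2S) arm | COc1ccc(C(=O)[C@@H](C)Oc2ccc([C@H]3O[C@@H](c4ccc(O[C@@H](C)[C@@H](O)c5ccc(OC)c(OC)c5)c(OC)c4)[C@H](C)[C@H]3C)cc2OC)cc1OC | intermediate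
23 | target CNP0116650.16 | COc1ccc([C@@H](O)[C@@H](C)Oc2ccc([C@H]3O[C@@H](c4ccc(O[C@@H](C)[C@@H](O)c5ccc(OC)c(OC)c5)c(OC)c4)[C@H](C)[C@H]3C)cc2OC)cc1OC | target

## Step count and least certain steps

Total: 17 steps. Longest linear sequence: 10 steps (1, 3, 4, 5, 6, 10, 11, 12, 16, 17); the two arm electrophiles are made in two side sequences of three steps each.

**Step 5 (key step, proposed new method).**
- What may go wrong: cycloreversion of the radical cation to 3 and 5 instead of capture by water. Loss of stereospecificity if the bond breaks fully before water arrives, so that a free 1,4-radical cation is attacked on either face and gives the all-trans ring. Attack at C5 instead of C2. Further oxidation or acid epimerisation of 8 at C2.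
- Fallback (known chemistry, from 3, rejoining at 9): the cis end is taken from a syn crotylation and the trans end from an oxocarbenium reduction. Ozonolysis of 3 (O3, then Me2S) gives 4-(benzyloxy)-3-methoxybenzaldehyde F1. Brown crotylation with the antipode of (Z)-crotyl-B(Ipc)2 that delivers the syn alcohol gives (1S,2R)-1-[4-(benzyloxy)-3-methoxyphenyl]-2-methylbut-3-en-1-ol F2. Hydroboration with 9-BBN and oxidation gives the 1,4-diol F3, and TEMPO/PhI(OAc)2 closes it to the cis lactone F4. Methylation of its enolate (LiN(iPr)2, MeI, −78 °C) anti to the neighbouring methyl gives the dimethyl lactone F5. Addition of [4-(tert-butyldimethylsilyloxy)-3-methoxyphenyl]lithium F6, made from commercial 4-bromo-2-methoxyphenyl tert-butyldimethylsilyl ether and n-BuLi, gives hemiketal F7. Et3SiH with BF3·OEt2 at −78 °C reduces it by inside attack of hydride on the 2-aryl oxocarbenium ion, cis to the C4 methyl, so that ring B ends trans to it, giving the silyl-protected tetrahydrofuran F8. Bu4NF then gives 9.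

**Step 3 (crossed [2+2]).**
- What may go wrong: homodimerisation of 3, because neutral 3 is a better nucleophile than 5 towards the radical cation, and cycloreversion of the product if it is oxidised by the catalyst system.
- Fallback (from 3, rejoining at 6): use the homodimerisation. Hole-catalysed dimerisation of 3 alone, the established reaction of isoeugenol ethers, gives the racemic C2-symmetric all-trans bis(benzyl ether) F9. Its two rings are equivalent, so hydrogenolysis stopped near half conversion (H2, Pd/C, with recycling) gives a single mono-phenol F10, and pivaloylation with 4 gives 6.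

**Step 4 (resolution).**
- What may go wrong: insufficient separation or throughput on the chiral phase for a weakly polar molecule without hydrogen-bond donors, and uncertainty in assigning which enantiomer is 7.
- Fallback (from 6, rejoining at 7): classical resolution through diastereomeric esters. Methanolysis of 6 gives the racemic phenol F10 (the compound of the fallback to step 3). Acylation with camphanic chloride (the enantiomer that furnishes the wanted ester as the less soluble isomer) gives two diastereomeric camphanates, from which the one with the (1S,2S,3R,4R) cyclobutane, F11, is obtained by crystallisation; its crystal structure also fixes the absolute configuration. Methanolysis gives the enantiopure phenol F12, and pivaloylation with 4 gives 7.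

**Step 11 (and its twin, step 17; Felkin–Anh reduction).**
- What may go wrong: poor facial selectivity if chelation through the aryloxy and ortho-methoxy oxygens competes with the Felkin–Anh path, which would give the erythro alcohol.
- Fallback (from 15, rejoining at 16, no new compound): replace substrate control by catalyst control. Noyori asymmetric transfer hydrogenation with RuCl[(R,R)-TsDPEN](p-cymene) in HCO2H/Et3N is the antipode expected to give the (S)-carbinol, by analogy with simple aryl ketones and allowing for the changed CIP priority. For 22 to 23 the (S,S)-catalyst would be used.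

**Step 10 (and its twin, step 16; phenol alkylation).**
- What may go wrong: epimerisation of the aryloxy-bearing carbon of 15, or racemisation of 14 through its enolate, under carbonate, which would erode the configuration of the arm.
- Fallback (from 9 and 13, rejoining at 15, no new compound): Mitsunobu etherification of 9 with hydroxy ketone 13 (PPh3, diisopropyl azodicarboxylate, toluene, 0 °C). It runs without base and also inverts the carbinol carbon, and it saves the tosylation. Step 16 is the same displacement with 17 and 21 and would be judged by the outcome of step 10.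

## Further compounds

F1 | step 5 | 4-(benzyloxy)-3-methoxybenzaldehyde | O=Cc1ccc(OCc2ccccc2)c(OC)c1
F2 | step 5 | (1S,2R)-1-[4-(benzyloxy)-3-methoxyphenyl]-2-methylbut-3-en-1-ol (syn) | COc1cc(ccc1OCc1ccccc1)[C@H]([C@H](C)C=C)O
F3 | step 5 | (1S,2R)-1-[4-(benzyloxy)-3-methoxyphenyl]-2-methylbutane-1,4-diol | COc1cc(ccc1OCc1ccccc1)[C@H]([C@H](C)CCO)O
F4 | step 5 | (4R,5S)-5-[4-(benzyloxy)-3-methoxyphenyl]-4-methyldihydrofuran-2(3H)-one (4,5-cis) | COc1cc(ccc1OCc1ccccc1)[C@H]1OC(=O)C[C@H]1C
F5 | step 5 | (3R,4R,5S)-5-[4-(benzyloxy)-3-methoxyphenyl]-3,4-dimethyldihydrofuran-2(3H)-one (3,4-trans, 4,5-cis) | COc1cc(ccc1OCc1ccccc1)[C@H]1OC(=O)[C@H](C)[C@H]1C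
F6 | step 5 | [4-(tert-butyldimethylsilyloxy)-3-methoxyphenyl]lithium | [Li]c1ccc(O[Si](C)(C)C(C)(C)C)c(OC)c1
F7 | step 5 | hemiketal from F5 and F6, anomeric carbon unassigned | COc1cc(ccc1OCc1ccccc1)[C@H]1OC(O)(c2ccc(O[Si](C)(C)C(C)(C)C)c(OC)c2)[C@H](C)[C@H]1C
F8 | step 5 | (2S,3R,4R,5R)-2-[4-(benzyloxy)-3-methoxyphenyl]-5-[4-(tert-butyldimethylsilyloxy)-3-methoxyphenyl]-3,4-dimethyltetrahydrofuran | COc1cc(ccc1OCc1ccccc1)[C@H]1O[C@@H](c2ccc(O[Si](C)(C)C(C)(C)C)c(OC)c2)[C@H](C)[C@H]1C
F9 | step 3 | racemic all-trans 1,2-bis[4-(benzyloxy)-3-methoxyphenyl]-3,4-dimethylcyclobutane (one enantiomer drawn) | COc1cc(ccc1OCc1ccccc1)[C@@H]1[C@@H](c2ccc(OCc3ccccc3)c(OC)c2)[C@H](C)[C@H]1C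
F10 | step 3 | racemic all-trans 1-[4-(benzyloxy)-3-methoxyphenyl]-2-(4-hydroxy-3-methoxyphenyl)-3,4-dimethylcyclobutane (one enantiomer drawn; also formed in the fallback to step 4) | COc1cc(ccc1OCc1ccccc1)[C@@H]1[C@@H](c2ccc(O)c(OC)c2)[C@H](C)[C@H]1C
F11 | step 4 | camphanate of the (1S,2S,3R,4R) cyclobutane phenol (single diastereomer; the SMILES omits the stereocenters of the camphanoyl group) | COc1cc(ccc1OCc1ccccc1)[C@@H]1[C@@H](c2ccc(OC(=O)C34CCC(C)(C(=O)O3)C4(C)C)c(OC)c2)[C@H](C)[C@H]1C
F12 | step 4 | (1S,2S,3R,4R)-1-[4-(benzyloxy)-3-methoxyphenyl]-2-(4-hydroxy-3-methoxyphenyl)-3,4-dimethylcyclobutane, single enantiomer | COc1cc(ccc1OCc1ccccc1)[C@@H]1[C@@H](c2ccc(O)c(OC)c2)[C@H](C)[C@H]1C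
F0 | step 11 | none | none
F0 | step 10 | none | none
A1 | alternative 1 | 2-[3-methoxy-4-(triisopropylsilyloxy)phenyl]-1-[(2S,5S)-2,5-dimethylpyrrolidin-1-yl]ethan-1-one | COc1cc(CC(=O)N2[C@@H](C)CC[C@@H]2C)ccc1O[Si](C(C)C)(C(C)C)C(C)C
A2 | alternative 1 | (E)-but-2-ene | C/C=C/C
A3 | alternative 1 | all-trans 2-(ring B)-3,4-dimethylcyclobutanone | O=C1[C@@H](c2ccc(O[Si](C(C)C)(C(C)C)C(C)C)c(OC)c2)[C@H](C)[C@H]1C
A4 | alternative 1 | all-trans 5-(ring B)-3,4-dimethyldihydrofuran-2(3H)-one | O=C1O[C@@H](c2ccc(O[Si](C(C)C)(C(C)C)C(C)C)c(OC)c2)[C@H](C)[C@H]1C
A5 | alternative 2 | cis-2-(ring B)-5-(ring A)-4-[(Z)-ethylidene]-1,3-dioxolane | COc1cc(ccc1OCc1ccccc1)[C@H]1O[C@@H](c2ccc(O[Si](C(C)C)(C(C)C)C(C)C)c(OC)c2)O/C1=C\C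
A6 | alternative 2 | 2-(ring A)-4-methyl-5-(ring B)-tetrahydrofuran-3-one | COc1cc(ccc1OCc1ccccc1)[C@H]1O[C@@H](c2ccc(O[Si](C(C)C)(C(C)C)C(C)C)c(OC)c2)[C@H](C)C1=O
A7 | alternative 3 | dimethyl trans-2-[4-(benzyloxy)-3-methoxyphenyl]-3-methylcyclopropane-1,1-dicarboxylate | COc1cc(ccc1OCc1ccccc1)[C@H]1[C@H](C)C1(C(=O)OC)C(=O)OC
A8 | alternative 3 | 4-(allyloxy)-3-methoxybenzaldehyde | O=Cc1ccc(OCC=C)c(OC)c1
A9 | alternative 3 | 2,5-cis-diaryl-3-methyltetrahydrofuran-4,4-diester | COc1cc(ccc1OCc1ccccc1)[C@H]1O[C@@H](c2ccc(OCC=C)c(OC)c2)C(C(=O)OC)(C(=O)OC)[C@H]1C
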